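**Retrosynthetic overview**
1. The target 3 is the 15-acetate of (13E)-labd-13-ene-8α,15-diol. Its C15–O bond and 13E alkene are disconnected together by a [3,3]-sigmatropic 1,3-acyloxy shift, leading back to the tertiary allylic acetate 2.
2. Compound 2 is disconnected at the ester C–O bond to (−)-sclareol 1, by site-selective acetylation of the side-chain 13-OH over the ring 8-OH.
3. No ring is formed. Rings A and B (the trans-decalin) with C5, C8, C9 and C10 are bought intact in 1, and C13 of 1 is a sacrificial stereocentre.

Assumption: natural (−)-sclareol (from clary sage, a bulk fragrance intermediate) is taken as the commercial chiral starting material. The target is read as (13E)-8α-hydroxylabd-13-en-15-yl acetate, (5S,8R,9R,10S), the same absolute series as 1.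

**Route**

Step 1
Reactants: 1 (−)-sclareol, (13R)-labd-14-ene-8α,13-diol
Product: 2 (13R)-8α-hydroxylabd-14-en-13-yl acetate (sclareol 13-O-acetate)
Conditions: AcCl (1.3 equiv), PhNMe2 (2.5 equiv), CH2Cl2, 0 °C to rt, stopped at about 80% conversion
Reagents that add atoms: acetyl chloride, CC(=O)Cl
Why: O-acylation with an acyl chloride and a tertiary amine should go faster at the side-chain tertiary allylic 13-OH (on a freely rotating chain, next to a flat vinyl group) than at the ring 8α-OH (buttressed by C9, its side chain and the C10 quaternary centre), so limiting AcCl should give mainly the 13-monoacetate, with no stereocentre touched; unreacted 1 and a little diacetate are separated on silica and 1 is recycled.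

Step 2
Reactants: 2 (13R)-8α-hydroxylabd-14-en-13-yl acetate
Product: 3 (13E)-8α-hydroxylabd-13-en-15-yl acetate (target)
Conditions: PdCl2(CH3CN)2 (5 mol%), dry THF, rt, 12–24 h
Reagents that add atoms: none
Why: This is a divalent-palladium-catalysed [3,3]-sigmatropic allylic ester (1,3-acyloxy) rearrangement in which the catalyst binds the terminal vinyl group and the acetate carbonyl oxygen is delivered to C15 through a six-membered chair-like array with the large C12 chain, not the C16 methyl, pseudo-equatorial, so the C15–O bond and the 13E alkene form together, C13 is erased, C5, C8, C9 and C10 are untouched, and the trisubstituted alkene product no longer binds the catalyst, which makes the shift effectively irreversible; the minor 13Z isomer is removed on AgNO3-impregnated silica.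

**Compound list**
1 | (−)-sclareol, (13R)-labd-14-ene-8α,13-diol | C=C[C@](C)(O)CC[C@@H]1[C@@]2(C)CCCC(C)(C)[C@@H]2CC[C@@]1(C)O | starting material
2 | (13R)-8α-hydroxylabd-14-en-13-yl acetate | C=C[C@](C)(OC(C)=O)CC[C@@H]1[C@@]2(C)CCCC(C)(C)[C@@H]2CC[C@@]1(C)O | intermediate
3 | (13E)-8α-hydroxylabd-13-en-15-yl acetate, (5S,8R,9R,10S) | CC(=O)OC/C=C(\C)CC[C@@H]1[C@@]2(C)CCCC(C)(C)[C@@H]2CC[C@@]1(C)O | target

**Totals**
Total step count: 2. Longest linear sequence: 2.

**Steps most likely to fail**
The route has only two steps, so both are given, the riskier one first.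

Step 1 (site selectivity between two tertiary hydroxyls). The selectivity rests on a steric argument, not on a result I can point to for this exact mono-acetylation. If it gives an inseparable or near-statistical mixture, the fallback sets out from 1 and comes back at 3, bypassing 2. Exhaustive acetylation of 1 (AcCl in excess, PhNMe2, CH2Cl2, rt, 48 h) gives sclareol 8,13-diacetate F1. The same divalent-palladium [3,3] shift (PdCl2(CH3CN)2, THF, rt) gives (13E)-labd-13-ene-8α,15-diyl diacetate F2. KOH in MeOH/H2O at reflux removes both esters to give (13E)-labd-13-ene-8α,15-diol F3, which can also be freed of any 13Z isomer at this stage. Ac2O in pyridine at 0 °C without DMAP then acetylates only the primary allylic hydroxyl and gives 3. This replaces the tertiary-versus-tertiary discrimination with an easy primary-versus-tertiary one, at the cost of two extra steps.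

Step 2 (free 8-OH under a Lewis-acidic palladium salt, and alkene geometry). The 8-OH could capture C13 after ionisation or oxypalladation and give cyclic ethers of the manoyl oxide type (8,13-epoxylabd-14-enes). The E/Z ratio is also only moderate for a methyl-versus-CH2R choice, so some 13Z isomer must be expected and separated. If the free hydroxyl interferes, the fallback sets out from 2 and comes back at 3. Silylation of the 8-OH with N-(trimethylsilyl)imidazole (CH2Cl2, rt) gives (13R)-8α-(trimethylsilyloxy)labd-14-en-13-yl acetate F4. The rearrangement with PdCl2(CH3CN)2 in dry THF then gives (13E)-8α-(trimethylsilyloxy)labd-13-en-15-yl acetate F5. Mild acidolysis (AcOH/THF/H2O 3:1:1, rt) removes the silyl group without touching the primary allylic acetate and gives 3.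

**Further compounds**
F1 | step 1 | sclareol 8,13-diacetate, (13R)-labd-14-ene-8α,13-diyl diacetate | C=C[C@](C)(OC(C)=O)CC[C@@H]1[C@@]2(C)CCCC(C)(C)[C@@H]2CC[C@@]1(C)OC(C)=O
F2 | step 1 | (13E)-labd-13-ene-8α,15-diyl diacetate | CC(=O)OC/C=C(\C)CC[C@@H]1[C@@]2(C)CCCC(C)(C)[C@@H]2CC[C@@]1(C)OC(C)=O
F3 | step 1 | (13E)-labd-13-ene-8α,15-diol | OC/C=C(\C)CC[C@@H]1[C@@]2(C)CCCC(C)(C)[C@@H]2CC[C@@]1(C)O
F4 | step 2 | (13R)-8α-(trimethylsilyloxy)labd-14-en-13-yl acetate | C=C[C@](C)(OC(C)=O)CC[C@@H]1[C@@]2(C)CCCC(C)(C)[C@@H]2CC[C@@]1(C)O[Si](C)(C)C
F5 | step 2 | (13E)-8α-(trimethylsilyloxy)labd-13-en-15-yl acetate | CC(=O)OC/C=C(\C)CC[C@@H]1[C@@]2(C)CCCC(C)(C)[C@@H]2CC[C@@]1(C)O[Si](C)(C)C
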